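## Structural features

The target is a cyclohexene (ring carbons C1–C6, alkene C4=C5) cis-fused to an oxirane across C1–C6. C1 is fully substituted and carries the exocyclic C7H2 benzoate, C2 carries a free hydroxyl and C3 a second benzoate; this numbering is used for every compound below. The four stereocentres are contiguous (C6–C1–C2–C3; 1R,2S,3S,6S): the oxirane oxygen lies on one face, while C7, the C2 hydroxyl and the C3 benzoate all lie on the other. The oxirane is allylic and is opened by acid much more easily than an acetal is cleaved. The C2 hydroxyl is trans to the oxirane oxygen and can start a Payne rearrangement under strong base, and the C3 benzoate can migrate to the cis O2. The real difficulty is the oxygenated quaternary C1 in one absolute configuration, together with the differentiation of four oxygen functions (plus a temporary fifth at C6) on the correct faces. The key step exploits the fact that C7, C1 and C2, each bearing oxygen, are the benzylic, ipso and phenolic carbons of an ortho-hydroxymethyl phenol, and C3–C6 are its four remaining ring CH groups. Joining the benzylic oxygen to C1 by oxidative dearomatisation delivers all seven carbons, the C1–O bond and a C3=C4–C5=C6 diene ready for cis-1,4 oxygenation; C1 is then the only centre needing external chirality.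

## Logic of the disconnections

13 ⇒ 11 + 12. The acyl C–O bond of the C3 ester is cut. This ester is the one that can migrate to the cis O2, so it is added last and under near-neutral conditions. The gain is a mono-ester, 11. The forward step must acylate O3 in preference to O2, which is helped by O2 lying next to the quaternary C1.

11 ⇒ 10. The C6–O bond of the oxirane is cut; the oxygen stays on C1 and C6 receives a sulfonate on the opposite face. The vinyl oxirane is the most acid-sensitive function, so it is unveiled only after the last acid step. The forward step needs C1–O and C6–O trans, and a base that neither removes the C7 ester nor starts a Payne equilibration.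

10 ⇒ 9. O2 and O3 are tied back into an isopropylidene acetal. They must be masked while O6 is sulfonylated. The acetal is removed at this point, before the oxirane exists, because an acetal cannot be cleaved by acid in the presence of a vinyl oxirane. The demand is that the allylic sulfonate survives acid-catalysed acetal exchange.

9 ⇒ 8. The S–O bond at O6 is cut, leaving a trans-1,6-diol. The forward step must sulfonylate the secondary allylic hydroxyl and leave the tertiary one untouched.

8 ⇒ 6 + 7. The C7–O ester bond is cut and C7 is rejoined to the C1 oxygen as a spiro-oxirane. C7 is the only unhindered electrophilic carbon, and the C1–O bond, with the C1 configuration, passes through untouched. One ester and the tertiary alcohol collapse into a three-membered ring. The forward step needs attack at C7 and not C1, and no free alkoxide at O6, which is trans to the oxirane oxygen and would invert C1 by Payne rearrangement.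

6 ⇒ 5. The two acetal C–O bonds are cut, giving a triol. The forward step relies on only the cis-vicinal O2/O3 pair closing a five-membered acetal.

5 ⇒ 3 (through 4). The C3–O and C6–O bonds are cut; both oxygens trace back to one molecule of dioxygen. Cis-1,4 oxygens flanking an alkene are the retron of a [4+2] addition of dioxygen. Two stereocentres and two C–O bonds are removed and a 1,3-diene remains. Oxygen must approach the face that carries the C2 hydroxyl and C7.

3 ⇒ 2. The C2–H bond is cut (carbinol to ketone), leaving the planar dienone. The forward step needs 1,2-hydride delivery from the face of the oxirane oxygen, and it must be faster than the [4+2] dimerisation of 2.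

2 ⇒ 1. The C1–O bond of the spiro-oxirane is cut and the ring rearomatised. C7, C1, C2 and their oxygens then come from one commercial arene and all stereochemistry is removed. The forward step needs enantioface selection at C1 by a chiral oxidant. 1 is used without protecting or blocking groups: the benzylic hydroxyl is the nucleophile, and a ring substituent added to slow dimerisation would later have to be removed from a sensitive diene.

## Other disconnections considered

Alternative 1: The C1–C6 ring bond and the C7–O bond are cut, going back from the fused isoxazoline A1 to the open-chain Z-enal oxime A2. In the forward step NaOCl would turn A2 into a nitrile oxide that adds intramolecularly across the C1=C7 silyl enol ether.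
- In favour: the reaction class is well precedented, and on this point it is better than the chosen key step, which is new as an asymmetric process. The carbocycle and the oxygenated quaternary C1 form in one C–C bond-forming event. The C2/C3 diol would come from the chiral pool, so the absolute configuration is not in doubt, which is also better than the chosen plan. O1 and O7 are differentiated from the start.
- Against: A2 is itself a multistep target (regioselective enol silylation next to an alkoxy centre, Z-enal). Face selectivity at C1 rests on substrate control by the acetal and is not assured. Hypochlorite may chlorinate the enol ether. After the cycloaddition, N–O cleavage, stereoselective reduction at C6, desilylation, oxirane closure, acetal removal and two benzoylations would remain.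
- Comparison: structurally it creates C1 late under acyclic control, whereas the chosen plan sets C1 first and relays it in the ring. Mechanistically it is a dipolar cycloaddition against an oxidative dearomatisation. In step count it would be roughly twice as long.

Alternative 2: The C2–O and C3–O bonds are cut, going back from the diene diol A3 to benzyl acetate A4. In the forward step whole cells expressing toluene dioxygenase would add dioxygen to the ortho and meta carbons on one face.
- In favour: one operation on a commodity arene would give all seven carbons and the cis C2/C3 diol in the absolute sense the target needs (the 1S and 2R centres of A3 become C3 and C2). The remaining C1=C6–C5=C4 diene invites singlet-oxygen addition across C1/C4 on the face away from the protected diol, and phosphite removal of one peroxide oxygen would leave the C1–C6 vinyl oxirane trans to the diol. That facial control is steric and more secure than the hydrogen-bond direction used here. The whole route is estimated at six to seven steps. On precedent of the key step, on certainty of absolute configuration and on step count this alternative is the equal or the better of the chosen plan.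
- Against: it needs fermentation with a recombinant organism. A3 would rearomatise by loss of water under acid or heat. C7 arrives as an acetate that must be exchanged for a benzoate beside other esters. The deoxygenation must remove the right peroxide oxygen. Regioselective O3 benzoylation is needed there as here (equal).
- Comparison: structurally it sets C2/C3 first and C1/C6 last, the reverse of the chosen plan. The chosen plan is kept because it needs only a small-molecule catalyst and standard glassware, and because its first step is the reaction to be explored.

Alternative 3: The C3–C4 bond is cut, going back from A5 to the acyclic Z-iodoalkenyl aldehyde A6. In the forward step CrCl2 with catalytic NiCl2 would convert the vinyl iodide into a vinylchromium species that adds to the C3 aldehyde (Nozaki–Hiyama–Kishi reaction).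
- In favour: the coupling tolerates esters and oxiranes. In A5 O3 is free and O2 is silylated, so the C3 benzoate would need no regioselection, which is better than step 9 of the chosen plan. Only two steps would follow the key step.
- Against: C1, C2, C6 and the oxirane must already be present in A6, an epimerisable α-silyloxy aldehyde next to a quaternary oxirane carbon; it would be long to make and fragile. The C3 configuration is created in the ring closure under uncertain control. A stoichiometric excess of toxic divalent chromium is needed. The final fluoride desilylation could move the benzoate from O3 to the cis O2.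
- Comparison: structurally the stereocentres are assembled in an open chain instead of being relayed in a ring. Mechanistically it is a precedented organometallic addition (better) against a new oxidation. In step count it is clearly longer, since the precursor alone would probably exceed nine steps.

Key step: step 1

Assumption: ArI* is the C2-symmetric iodoarene 2,2′-[(2-iodo-1,3-phenylene)bis(oxy)]bis(N-mesitylpropanamide), available in both antipodes from lactic esters. Which antipode gives (R)-2 cannot be predicted with confidence, so the route is written for the one that does, to be found by one trial with each.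

## Route

Step 1
Reactants: 1 2-(hydroxymethyl)phenol (salicyl alcohol)
Product: 2 (R)-1-oxaspiro[2.5]octa-5,7-dien-4-one
Conditions: ArI* (10 mol %), dried mCPBA (1.2 equiv), CH2Cl2–(CF3)2CHOH (10:1), 4 Å MS, −20 °C; cold solution used at once
Reagents that add atoms: none
Why: Proposed new method: mCPBA should oxidise ArI* to a trivalent aryliodine species that takes up the more acidic phenolic oxygen of 1 as a ligand; reductive departure of monovalent ArI then makes the ring electrophilic at C1 and the tethered benzylic oxygen bonds there, giving the C1–O bond, the oxirane and the C2 carbonyl conjugated to the C3=C4–C5=C6 diene. The closest known reactions are the racemic periodate oxidation of ortho-hydroxybenzyl alcohols to spiro-oxiranyl dienones (Adler–Becker oxidation) and chiral iodoarene/mCPBA-catalysed dearomative spirolactonisations of phenols, in which a carboxylic acid plays the part of the hydroxymethyl group. The oxirane closes in a 3-exo-trig mode: oxygen attacks the sp2 ipso carbon and the π bond that is broken lies outside the new ring. C1 is the only new stereocentre and is set by the catalyst, whose two lactamide arms fold over the iodine centre through N–H···O hydrogen bonds and should expose one face of the iodine-bound phenoxide to the CH2OH oxygen. Regioselectivity is secured by the substrate, because the ortho CH2OH can reach no ring carbon other than C1, provided that water is excluded so that no external nucleophile attacks the para position. Chemoselectivity (phenol before benzylic alcohol, no oxidation to the aldehyde) rests on the preference of iodine for the phenoxide ligand and on the low temperature. As 2 dimerises by [4+2] cycloaddition on standing, it is neither concentrated nor warmed.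

Step 2
Reactants: 2 (R)-1-oxaspiro[2.5]octa-5,7-dien-4-one
Product: 3 (3R,4S)-1-oxaspiro[2.5]octa-5,7-dien-4-ol
Conditions: CeCl3·7H2O (1.2 equiv), NaBH4 (3 equiv), MeOH–CH2Cl2, −78 °C; cold NaHCO3 aq. work-up
Reagents that add atoms: none
Why: Luche reduction: cerium-activated borohydride adds 1,2 to the dienone and should outrun the dimerisation. The ring of 2 is planar, so the spiro-oxirane is the only face-differentiating element; chelation of trivalent cerium between the carbonyl and oxirane oxygens swings C7 over the upper face, and hydride should enter from the face of the oxirane oxygen (chelation-controlled addition to an α-alkoxy ketone). The new C2 hydroxyl is thus placed cis to C7 and trans to the oxirane oxygen.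

Step 3
Reactants: 3 (3R,4S)-1-oxaspiro[2.5]octa-5,7-dien-4-ol
Product: 5 (3S,4S,5S,8R)-1-oxaspiro[2.5]oct-6-ene-4,5,8-triol, via endoperoxide 4 (not isolated)
Conditions: O2, tetraphenylporphyrin (cat.), hν (visible), CH2Cl2, solid NaHCO3, −78 °C; then thiourea, MeOH, −78 °C → rt
Reagents that add atoms: oxygen, O=O
Why: [4+2] cycloaddition of singlet oxygen to the 1,3-diene, then thiourea reduction of the O–O bond to the cis-1,4-diol. In a solvent that does not hydrogen-bond, the allylic C2 hydroxyl should steer oxygen to its own face, and the lone pairs of the oxirane oxygen disfavour attack on the other face, so the C3 and C6 oxygens should end cis to the C2 hydroxyl. Any adduct from the other face has a trans-2,3-diol, does not form the cis-fused acetal and is removed in step 4.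

Step 4
Reactants: 5 (3S,4S,5S,8R)-1-oxaspiro[2.5]oct-6-ene-4,5,8-triol
Product: 6 (3S,4S,5S,8R)-4,5-O-isopropylidene-1-oxaspiro[2.5]oct-6-ene-4,5,8-triol
Conditions: Me2C(OMe)2, PPTS (cat.), acetone, 0 °C → rt
Reagents that add atoms: 2,2-dimethoxypropane, COC(C)(C)OC
Why: Acid-catalysed transacetalisation; only the cis-vicinal O2/O3 pair can close a five-membered dioxolane, which leaves the C6 hydroxyl free. The oxirane carbon C1 is flanked by two oxygen-bearing carbons, which disfavours its ionisation under this weak acid.

Step 5
Reactants: 6 (3S,4S,5S,8R)-4,5-O-isopropylidene-1-oxaspiro[2.5]oct-6-ene-4,5,8-triol; 7 cesium benzoate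
Product: 8 [(1S,2S,3S,6R)-1,6-dihydroxy-2,3-(isopropylidenedioxy)cyclohex-4-en-1-yl]methyl benzoate
Conditions: 7 (2 equiv), PhCO2H (1.2 equiv), DMF, 80 °C
Reagents that add atoms: cesium benzoate (7), [Cs+].[O-]C(=O)c1ccccc1
Why: SN2 opening of the 2,2-disubstituted oxirane by carboxylate at the unhindered primary carbon C7; C1 keeps its C–O bond and configuration and becomes the tertiary alcohol. Benzoic acid protonates the alkoxide as it forms, so that no C6 alkoxide (trans to the oxirane oxygen) is available for a Payne rearrangement.

Step 6
Reactants: 8 [(1S,2S,3S,6R)-1,6-dihydroxy-2,3-(isopropylidenedioxy)cyclohex-4-en-1-yl]methyl benzoate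
Product: 9 [(1R,2S,3S,6R)-1-hydroxy-2,3-(isopropylidenedioxy)-6-(methylsulfonyloxy)cyclohex-4-en-1-yl]methyl benzoate
Conditions: MsCl (1.1 equiv), Et3N, CH2Cl2, −20 °C
Reagents that add atoms: methanesulfonyl chloride, CS(=O)(=O)Cl
Why: Sulfonylation of the secondary allylic C6 hydroxyl; the tertiary C1 hydroxyl reacts far more slowly and O2/O3 are masked. Only an O–S bond forms, so C6 keeps its configuration; the low temperature keeps the hydroxy mesylate from closing prematurely.

Step 7
Reactants: 9 [(1R,2S,3S,6R)-1-hydroxy-2,3-(isopropylidenedioxy)-6-(methylsulfonyloxy)cyclohex-4-en-1-yl]methyl benzoate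
Product: 10 [(1R,2S,3S,6R)-1,2,3-trihydroxy-6-(methylsulfonyloxy)cyclohex-4-en-1-yl]methyl benzoate
Conditions: TsOH·H2O (cat.), MeOH, rt
Reagents that add atoms: none
Why: Acid-catalysed acetal exchange with methanol, placed before oxirane formation because a vinyl oxirane would not survive the acid needed to cleave an acetonide. The allylic mesylate is flanked by oxygen-bearing carbons, which retards its ionisation, and that ionisation is not acid-catalysed.

Step 8
Reactants: 10 [(1R,2S,3S,6R)-1,2,3-trihydroxy-6-(methylsulfonyloxy)cyclohex-4-en-1-yl]methyl benzoate
Product: 11 [(1R,2S,3S,6S)-2,3-dihydroxy-7-oxabicyclo[4.1.0]hept-4-en-1-yl]methyl benzoate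
Conditions: DBU (1.5 equiv), MeCN, 0 °C → rt
Reagents that add atoms: none
Why: Intramolecular Williamson etherification (3-exo-tet): the C1 oxygen, on the face opposite to the mesylate, displaces it with inversion at C6 and gives the cis-fused oxirane on the face opposite to C7, O2 and O3. Neither O2 nor O3 can reach the rear of C6, and C6 has no neighbouring sp3 C–H, so elimination cannot compete. An amidine base is used instead of an alkoxide so as not to promote benzoate migration or Payne equilibration of the product.

Step 9
Reactants: 11 [(1R,2S,3S,6S)-2,3-dihydroxy-7-oxabicyclo[4.1.0]hept-4-en-1-yl]methyl benzoate; 12 benzoyl chloride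
Product: 13 [(1R,2S,3S,6S)-3-(benzoyloxy)-2-hydroxy-7-oxabicyclo[4.1.0]hept-4-en-1-yl]methyl benzoate
Conditions: 12 (1.05 equiv), Ph2BOCH2CH2NH2 (10 mol %), i-Pr2NEt, MeCN, 0 °C → rt
Reagents that add atoms: benzoyl chloride (12), O=C(Cl)c1ccccc1
Why: Regioselective monoacylation of a cis-1,2-diol under diarylborinic acid catalysis: the diol forms a tetracoordinate borinate whose more accessible oxygen is acylated. O3 is allylic and has one substituted neighbour, whereas O2 lies next to the fully substituted C1 bearing C7H2OBz, so the benzoate should go to O3; no stereocentre is touched.

## Compound list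

1 | 2-(hydroxymethyl)phenol (salicyl alcohol) | OCc1ccccc1O | starting material
2 | (R)-1-oxaspiro[2.5]octa-5,7-dien-4-one | C1[C@@]2(O1)C(=O)C=CC=C2 | intermediate
3 | (3R,4S)-1-oxaspiro[2.5]octa-5,7-dien-4-ol (C2 hydroxyl cis to C7, trans to the oxirane oxygen) | O[C@H]1C=CC=C[C@@]12CO2 | intermediate
4 | endoperoxide of 3: 2,3-dioxabicyclo[2.2.2]oct-7-ene with the O–O bridge from C3 to C6 on the face of the C2 hydroxyl, spiro-oxirane at C1 retained | O[C@H]1[C@@H]2C=C[C@@H](OO2)[C@@]13CO3 | intermediate
5 | (3S,4S,5S,8R)-1-oxaspiro[2.5]oct-6-ene-4,5,8-triol (O2, O3, O6 all cis, trans to the oxirane oxygen) | O[C@H]1[C@@H](O)C=C[C@@H](O)[C@@]12CO2 | intermediate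
6 | (3S,4S,5S,8R)-4,5-O-isopropylidene-1-oxaspiro[2.5]oct-6-ene-4,5,8-triol (acetal on O2/O3, C6–OH free) | O[C@@H]1C=C[C@@H]2OC(C)(C)O[C@@H]2[C@]13CO3 | intermediate
7 | cesium benzoate | [Cs+].[O-]C(=O)c1ccccc1 | starting material
8 | [(1S,2S,3S,6R)-1,6-dihydroxy-2,3-(isopropylidenedioxy)cyclohex-4-en-1-yl]methyl benzoate | O[C@@H]1C=C[C@@H]2OC(C)(C)O[C@@H]2[C@]1(O)COC(=O)c1ccccc1 | intermediate
9 | [(1R,2S,3S,6R)-1-hydroxy-2,3-(isopropylidenedioxy)-6-(methylsulfonyloxy)cyclohex-4-en-1-yl]methyl benzoate | CS(=O)(=O)O[C@@H]1C=C[C@@H]2OC(C)(C)O[C@@H]2[C@]1(O)COC(=O)c1ccccc1 | intermediate
10 | [(1R,2S,3S,6R)-1,2,3-trihydroxy-6-(methylsulfonyloxy)cyclohex-4-en-1-yl]methyl benzoate | CS(=O)(=O)O[C@@H]1C=C[C@H](O)[C@H](O)[C@]1(O)COC(=O)c1ccccc1 | intermediate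
11 | [(1R,2S,3S,6S)-2,3-dihydroxy-7-oxabicyclo[4.1.0]hept-4-en-1-yl]methyl benzoate | O=C(OC[C@]12O[C@H]1C=C[C@H](O)[C@@H]2O)c1ccccc1 | intermediate
12 | benzoyl chloride | O=C(Cl)c1ccccc1 | starting material
13 | [(1R,2S,3S,6S)-3-(benzoyloxy)-2-hydroxy-7-oxabicyclo[4.1.0]hept-4-en-1-yl]methyl benzoate | O=C(OC[C@]12O[C@H]1C=C[C@H](OC(=O)c1ccccc1)[C@@H]2O)c1ccccc1 | target

## Step count and least certain steps

Total: 9 steps. Longest linear sequence: 9 steps from 1 (7 and 12 enter as reagents).

Step 1 (key step, new method).
- Risk: loss of enantioface control if the three-membered ring closes from a loosely bound or free phenoxenium-type intermediate and not inside the chiral iodine complex. Competing oxidation of the benzylic alcohol to the aldehyde and [4+2] dimerisation of the product before reduction are also possible.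
- Fallback (known chemistry; sets out from 1, returns at 3): oxidation of 1 with NaIO4 in water at 0 °C (Adler–Becker oxidation, heptavalent iodine reduced to pentavalent) would give the racemic dienone F1. It is extracted cold and reduced as in step 2 to the racemic dienol F2. Kinetic resolution with immobilised Candida antarctica lipase B and vinyl acetate in MTBE should, by the usual empirical rule for secondary alcohols (quaternary spiro carbon as the large group, vinylic CH as the medium group), acetylate the (4R)-enantiomer to the acetate F3 and leave 3. Half of the material is sacrificed.

Step 2.
- Risk: hydride delivery to the other face (attack anti to the electronegative oxirane oxygen when chelation is weak), giving the C2 epimer. Dimerisation of 2 during transfer is a second risk.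
- Fallback (sets out from 1, returns at 13): the other hydride outcome is matched to the other catalyst antipode, and C1 is inverted later.
  - The enantiomeric catalyst would give the (S)-dienone F4, and hydride attack anti to the oxirane oxygen then gives the syn-dienol F5, in which C2 already has the target configuration.
  - Photooxygenation in MeOH (methylene blue), where hydrogen-bond direction is switched off, should occur on the face remote from both oxygen substituents to give the endoperoxide F6. Thiourea then gives the triol F7, whose C6 hydroxyl is trans to the oxirane oxygen.
  - Brief treatment with aqueous NaOH in t-BuOH (Payne rearrangement) lets O6 open the spiro-oxirane at C1 with inversion, giving the ring oxirane and the primary alcohol F8 with C1 in the target configuration.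
  - Acylation of the primary hydroxyl with 12 (2,4,6-collidine, CH2Cl2, −40 °C) gives the monobenzoate F9.
  - A Mitsunobu reaction with benzoic acid (PPh3, DIAD) at the allylic C3 hydroxyl inverts C3 and installs the second benzoate, giving 13.

Step 3.
- Risk: partial attack of oxygen on the lower face if the hydrogen bond is too weak to outweigh the steric presence of the hydroxyl. Acid-triggered rearomatisation of 3 is also possible (opening of the doubly allylic oxirane at C1, then loss of the C2 proton, returns 1).
- Fallback (sets out from 1, returns at 13; no compound beyond those of the step 2 fallback, F0): hydrogen-bond direction is given up. The dienone F4 is reduced without a chelating cation (Bu4NBH4, CH2Cl2, −78 °C), where attack anti to the oxirane oxygen should give the syn-dienol F5 on purpose. The sequence through the triol F7 and the benzoate F9 to 13 is then followed; in it oxygen is steered only by repulsion from two oxygen substituents on the same face.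

Step 5.
- Risk: if any alkoxide builds up, O6 opens the oxirane at C1 (Payne rearrangement), which inverts C1 and frees C7–OH. Opening at the neopentyl-type C7 may also be slow enough for benzoyl migration to compete.
- Fallback (sets out from 6, returns at 8): the offending hydroxyl is taken out of play. O6 is silylated (Et3SiCl, imidazole, CH2Cl2) to the silyl ether F10, the oxirane is opened with 7 as in step 5 to the hydroxy ester F11, and the silyl ether is cleaved with Bu4NF buffered with acetic acid to give 8. This costs two more steps.

Step 9.
- Risk: insufficient discrimination between O3 and O2, over-acylation, or base-induced migration of the new ester to O2.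
- Fallback (sets out from 10, returns at 13): the order is changed so that acylation precedes oxirane closure. In 10 the C2 hydroxyl sits next to the tertiary carbinol centre and is more shielded than in 11, so 12 (pyridine, CH2Cl2, −40 °C) should give the 3-benzoate F12. Closure with DBU as in step 8 then gives 13 directly, at the price of exposing the cis hydroxy ester to base.

## Further compounds

F1 | step 1 | racemic 1-oxaspiro[2.5]octa-5,7-dien-4-one | O=C1C=CC=CC12CO2
F2 | step 1 | racemic (3R*,4S*)-1-oxaspiro[2.5]octa-5,7-dien-4-ol (both enantiomers written) | O[C@H]1C=CC=C[C@@]12CO2.O[C@@H]1C=CC=C[C@]12CO2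
F3 | step 1 | (3S,4R)-1-oxaspiro[2.5]octa-5,7-dien-4-yl acetate | CC(=O)O[C@@H]1C=CC=C[C@]12CO2
F4 | step 2 | (S)-1-oxaspiro[2.5]octa-5,7-dien-4-one | C1[C@]2(O1)C(=O)C=CC=C2
F5 | step 2 | (3S,4S)-1-oxaspiro[2.5]octa-5,7-dien-4-ol (C2 hydroxyl cis to the oxirane oxygen) | O[C@H]1C=CC=C[C@]12CO2
F6 | step 2 | endoperoxide of F5: O–O bridge from C3 to C6 on the face opposite to the C2 hydroxyl and the oxirane oxygen | O[C@H]1[C@H]2C=C[C@H](OO2)[C@]13CO3
F7 | step 2 | (3R,4S,5R,8S)-1-oxaspiro[2.5]oct-6-ene-4,5,8-triol | O[C@H]1[C@H](O)C=C[C@H](O)[C@]12CO2
F8 | step 2 | (1R,2S,3R,6S)-1-(hydroxymethyl)-7-oxabicyclo[4.1.0]hept-4-ene-2,3-diol | OC[C@]12O[C@H]1C=C[C@@H](O)[C@@H]2O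
F9 | step 2 | [(1R,2S,3R,6S)-2,3-dihydroxy-7-oxabicyclo[4.1.0]hept-4-en-1-yl]methyl benzoate | O=C(OC[C@]12O[C@H]1C=C[C@@H](O)[C@@H]2O)c1ccccc1
F0 | step 3 | none | none
F10 | step 5 | O6 triethylsilyl ether of 6 | CC[Si](CC)(CC)O[C@@H]1C=C[C@@H]2OC(C)(C)O[C@@H]2[C@]13CO3
F11 | step 5 | O6 triethylsilyl ether of 8 | CC[Si](CC)(CC)O[C@@H]1C=C[C@@H]2OC(C)(C)O[C@@H]2[C@]1(O)COC(=O)c1ccccc1
F12 | step 9 | [(1R,2S,3S,6R)-3-(benzoyloxy)-1,2-dihydroxy-6-(methylsulfonyloxy)cyclohex-4-en-1-yl]methyl benzoate | CS(=O)(=O)O[C@@H]1C=C[C@H](OC(=O)c2ccccc2)[C@H](O)[C@]1(O)COC(=O)c1ccccc1
A1 | alternative 1 | fused isoxazoline: cyclohex-4-ene with O2/O3 acetonide, C1 tert-butyldimethylsilyl ether and a C7H2–O–N=C6 ring fused at C1–C6 | C1ON=C2C=C[C@@H]3OC(C)(C)O[C@@H]3[C@]12O[Si](C)(C)C(C)(C)C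
A2 | alternative 1 | open-chain (Z)-enal oxime carrying the O2/O3 acetonide and the C1=C7H2 tert-butyldimethylsilyl enol ether | O/N=C/C=C\[C@@H]1OC(C)(C)O[C@@H]1C(=C)O[Si](C)(C)C(C)(C)C
A3 | alternative 2 | (1S,2R)-3-(acetoxymethyl)cyclohexa-3,5-diene-1,2-diol | CC(=O)OCC1=CC=C[C@H](O)[C@@H]1O
A4 | alternative 2 | benzyl acetate | CC(=O)OCc1ccccc1
A5 | alternative 3 | target lacking the C3 benzoyl group and carrying a tert-butyldimethylsilyl ether on O2 | O=C(OC[C@]12O[C@H]1C=C[C@H](O)[C@@H]2O[Si](C)(C)C(C)(C)C)c1ccccc1
A6 | alternative 3 | acyclic aldehyde: 2-(tert-butyldimethylsilyloxy)-2-[2-(benzoyloxymethyl)-3-((Z)-2-iodovinyl)oxiran-2-yl]acetaldehyde | O=C[C@H](O[Si](C)(C)C(C)(C)C)[C@@]1(COC(=O)c2ccccc2)O[C@H]1/C=C\I
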